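**Retrosynthetic overview**
1. Target 21 ← protected oxolane 19 by desilylation, then hydrogenolysis of three aryl benzyl ethers.
2. Oxolane ring of 19 (ring B, closed last) ← 1,4-diol 17 by primary tosylate/Williamson closure ← hydride reduction of lactone 16.
3. Lactone Cα–carbinol bond of 15 ← intermolecular aldol of the potassium enolate of lactone 12 with 3,4-bis(benzyloxy)benzaldehyde 13 (fragment union).
4. trans-Lactone 12 (ring A, closed first) ← Evans syn-aldol of succinate imide 4 with O-benzylvanillin 5, then lactonisation, auxiliary removal, acid reduction and silylation.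
5. Ring order: γ-lactone (ring A) first; the same five atoms are later reduced and re-closed as the oxolane (ring B).

Assumption: compounds 1, 2, 5 and 13 are bought as cheap catalogue chemicals.

**Route**

Step 1
Reactants: 1 (S)-4-benzyl-1,3-oxazolidin-2-one; 2 methyl 4-chloro-4-oxobutanoate
Product: 4 methyl 4-[(4S)-4-benzyl-2-oxo-1,3-oxazolidin-3-yl]-4-oxobutanoate, via lithium oxazolidinide 3 (not isolated)
Conditions: n-BuLi (1.0 equiv), THF, −78 °C; then 2, −78 → 0 °C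
Reagents that add atoms: none
Why: N-acylation of the lithiated Evans auxiliary by the acid chloride, which reacts far faster than the methyl ester; no stereocentre is formed.

Step 2
Reactants: 4 methyl 4-[(4S)-4-benzyl-2-oxo-1,3-oxazolidin-3-yl]-4-oxobutanoate; 5 4-(benzyloxy)-3-methoxybenzaldehyde
Product: 7 methyl (3S,4S)-3-{[(4S)-4-benzyl-2-oxo-1,3-oxazolidin-3-yl]carbonyl}-4-[4-(benzyloxy)-3-methoxyphenyl]-4-hydroxybutanoate, via boron Z-enolate 6 (not isolated)
Conditions: Bu2BOTf (1.1 equiv), iPr2NEt (1.3 equiv), CH2Cl2, −78 → 0 °C; 5, −78 → 0 °C; pH 7 buffer, MeOH, 30% H2O2, 0 °C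
Reagents that add atoms: none
Why: Evans syn-aldol reaction in which soft enolisation occurs only at the imide α-CH2 to give the Z-boron enolate, which adds through a chair Zimmerman–Traxler transition state on the face away from the auxiliary benzyl group and so sets both new centres (3S,4S).

Step 3
Reactants: 7 methyl (3S,4S)-3-{[(4S)-4-benzyl-2-oxo-1,3-oxazolidin-3-yl]carbonyl}-4-[4-(benzyloxy)-3-methoxyphenyl]-4-hydroxybutanoate
Product: 8 (4S)-4-benzyl-3-{[(2S,3S)-2-[4-(benzyloxy)-3-methoxyphenyl]-5-oxooxolan-3-yl]carbonyl}-1,3-oxazolidin-2-one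
Conditions: PPTS (10 mol %), toluene, 60 °C
Reagents that add atoms: none
Why: Acid-catalysed lactonisation of the γ-hydroxy ester closes ring A by acyl substitution without touching either stereocentre, so the syn aldol becomes the 2,3-trans lactone.

Step 4
Reactants: 8 (4S)-4-benzyl-3-{[(2S,3S)-2-[4-(benzyloxy)-3-methoxyphenyl]-5-oxooxolan-3-yl]carbonyl}-1,3-oxazolidin-2-one
Product: 10 (2S,3S)-2-[4-(benzyloxy)-3-methoxyphenyl]-5-oxooxolane-3-carboxylic acid, via peroxy acid 9 (not isolated)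
Conditions: LiOH·H2O (2 equiv), 30% H2O2 (4 equiv), THF–H2O 3:1, 0 °C; aq. Na2SO3; 1 M HCl to pH 2
Reagents that add atoms: hydrogen peroxide, OO (as LiOOH; its oxygen becomes the carboxyl OH)
Why: Hydroperoxide cleavage of the Evans imide attacks the exocyclic carbonyl selectively at 0 °C, sulfite reduces the peroxy acid, and acidification re-closes any opened lactone, with both stereocentres untouched.

Step 5
Reactants: 10 (2S,3S)-2-[4-(benzyloxy)-3-methoxyphenyl]-5-oxooxolane-3-carboxylic acid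
Product: 11 (4R,5S)-5-[4-(benzyloxy)-3-methoxyphenyl]-4-(hydroxymethyl)oxolan-2-one
Conditions: BH3·SMe2 (1.5 equiv), THF, 0 °C → rt; MeOH quench
Reagents that add atoms: none
Why: Chemoselective borane reduction, since electrophilic borane reduces the free carboxylic acid much faster than the lactone; the geometry is unchanged and only the descriptor switches (3S → 4R) through priority rules.

Step 6
Reactants: 11 (4R,5S)-5-[4-(benzyloxy)-3-methoxyphenyl]-4-(hydroxymethyl)oxolan-2-one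
Product: 12 (4R,5S)-5-[4-(benzyloxy)-3-methoxyphenyl]-4-{[(tert-butyldimethylsilyl)oxy]methyl}oxolan-2-one
Conditions: TBSCl (1.2 equiv), imidazole (2.5 equiv), DMF, 0 °C → rt
Reagents that add atoms: tert-butyldimethylsilyl chloride (TBSCl), CC(C)(C)[Si](C)(C)Cl
Why: Silyl ether protection of the primary alcohol under mild conditions prevents translactonisation and masks the OH before enolate chemistry.

Step 7
Reactants: 12 (4R,5S)-5-[4-(benzyloxy)-3-methoxyphenyl]-4-{[(tert-butyldimethylsilyl)oxy]methyl}oxolan-2-one; 13 3,4-bis(benzyloxy)benzaldehyde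
Product: 15 (3R,4R,5S)-5-[4-(benzyloxy)-3-methoxyphenyl]-3-{(R)-[3,4-bis(benzyloxy)phenyl](hydroxy)methyl}-4-{[(tert-butyldimethylsilyl)oxy]methyl}oxolan-2-one, via potassium enolate 14 (not isolated)
Conditions: KN(SiMe3)2 (1.1 equiv), THF, −78 °C, 30 min; 13 (1.2 equiv), −78 °C, 1 h; AcOH/THF quench at −78 °C; chromatography
Reagents that add atoms: none
Why: Intermolecular aldol addition of lactone enolate 14 to aldehyde 13 forms the key C–C bond, the aldehyde adding anti to the neighbouring C4 CH2OTBS group (3,4-trans, C3 = R) while the loosely coordinated potassium enolate reacts through an open transition state that favours the erythro (syn) carbinol (R), the minor carbinol epimer being removed by chromatography.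

Step 8
Reactants: 15 (3R,4R,5S)-5-[4-(benzyloxy)-3-methoxyphenyl]-3-{(R)-[3,4-bis(benzyloxy)phenyl](hydroxy)methyl}-4-{[(tert-butyldimethylsilyl)oxy]methyl}oxolan-2-one
Product: 16 (3R,4R,5S)-5-[4-(benzyloxy)-3-methoxyphenyl]-3-{(R)-[3,4-bis(benzyloxy)phenyl][(tert-butyldimethylsilyl)oxy]methyl}-4-{[(tert-butyldimethylsilyl)oxy]methyl}oxolan-2-one
Conditions: TBSOTf (1.5 equiv), 2,6-lutidine (3 equiv), CH2Cl2, −78 → 0 °C
Reagents that add atoms: tert-butyldimethylsilyl trifluoromethanesulfonate (TBSOTf), CC(C)(C)[Si](C)(C)OS(=O)(=O)C(F)(F)F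
Why: Silylation of the hindered benzylic aldol hydroxyl at low temperature blocks retro-aldol cleavage in the hydride step and keeps this oxygen out of the later ring closure.

Step 9
Reactants: 16 (3R,4R,5S)-5-[4-(benzyloxy)-3-methoxyphenyl]-3-{(R)-[3,4-bis(benzyloxy)phenyl][(tert-butyldimethylsilyl)oxy]methyl}-4-{[(tert-butyldimethylsilyl)oxy]methyl}oxolan-2-one
Product: 17 (1S,2R,3S)-1-[4-(benzyloxy)-3-methoxyphenyl]-3-{(R)-[3,4-bis(benzyloxy)phenyl][(tert-butyldimethylsilyl)oxy]methyl}-2-{[(tert-butyldimethylsilyl)oxy]methyl}butane-1,4-diol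
Conditions: LiBH4 (3 equiv), THF, 0 °C → rt; aq. NH4Cl
Reagents that add atoms: none
Why: Hydride reduction of the lactone to the 1,4-diol touches only the acyl carbon, so all four stereocentres and the silyl and benzyl ethers survive.

Step 10
Reactants: 17 (1S,2R,3S)-1-[4-(benzyloxy)-3-methoxyphenyl]-3-{(R)-[3,4-bis(benzyloxy)phenyl][(tert-butyldimethylsilyl)oxy]methyl}-2-{[(tert-butyldimethylsilyl)oxy]methyl}butane-1,4-diol
Product: 19 (2S,3R,4S)-2-[4-(benzyloxy)-3-methoxyphenyl]-4-{(R)-[3,4-bis(benzyloxy)phenyl][(tert-butyldimethylsilyl)oxy]methyl}-3-{[(tert-butyldimethylsilyl)oxy]methyl}oxolane, via primary tosylate 18 (not isolated)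
Conditions: TsCl (1.2 equiv), pyridine, DMAP (cat.), 0 °C → rt; then 60 °C
Reagents that add atoms: none
Why: Selective sulfonylation of the primary hydroxyl followed by intramolecular Williamson etherification (5-exo-tet SN2 at the primary carbon) closes ring B without breaking the benzylic C–O bond, so C2 keeps its S configuration.

Step 11
Reactants: 19 (2S,3R,4S)-2-[4-(benzyloxy)-3-methoxyphenyl]-4-{(R)-[3,4-bis(benzyloxy)phenyl][(tert-butyldimethylsilyl)oxy]methyl}-3-{[(tert-butyldimethylsilyl)oxy]methyl}oxolane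
Product: 20 (R)-[3,4-bis(benzyloxy)phenyl]{(3S,4R,5S)-5-[4-(benzyloxy)-3-methoxyphenyl]-4-(hydroxymethyl)oxolan-3-yl}methanol
Conditions: Bu4NF (3 equiv), THF, 0 °C → rt
Reagents that add atoms: none
Why: Fluoride-mediated desilylation, driven by Si–F bond formation, removes both TBS ethers while the phenols are still benzylated and no C–O bond at a stereocentre is broken.

Step 12
Reactants: 20 (R)-[3,4-bis(benzyloxy)phenyl]{(3S,4R,5S)-5-[4-(benzyloxy)-3-methoxyphenyl]-4-(hydroxymethyl)oxolan-3-yl}methanol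
Product: 21 4-[(R)-hydroxy{(3S,4R,5S)-5-(4-hydroxy-3-methoxyphenyl)-4-(hydroxymethyl)oxolan-3-yl}methyl]benzene-1,2-diol
Conditions: H2 (1 atm), 10% Pd on carbon, EtOAc–MeOH 4:1, rt, stopped after uptake of 3 equiv H2; filtration under argon
Reagents that add atoms: none
Why: Catalytic hydrogenolysis of the three aryl benzyl ethers under neutral conditions is much faster than hydrogenolysis of the benzylic alcohol or the benzylic ring C–O bond, so the target is obtained with all stereocentres intact.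

**Compound list**
1 | (S)-4-benzyl-1,3-oxazolidin-2-one | O=C1OC[C@H](Cc2ccccc2)N1 | starting material
2 | methyl 4-chloro-4-oxobutanoate | COC(=O)CCC(Cl)=O | starting material
3 | lithium salt of 1 (N-lithio-(S)-4-benzyl-1,3-oxazolidin-2-one) | [Li]N1[C@@H](Cc2ccccc2)COC1=O | intermediate
4 | methyl 4-[(4S)-4-benzyl-2-oxo-1,3-oxazolidin-3-yl]-4-oxobutanoate | COC(=O)CCC(=O)N1[C@@H](Cc2ccccc2)COC1=O | intermediate
5 | 4-(benzyloxy)-3-methoxybenzaldehyde | COc1cc(C=O)ccc1OCc1ccccc1 | starting material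
6 | methyl (3Z)-4-[(4S)-4-benzyl-2-oxo-1,3-oxazolidin-3-yl]-4-[(dibutylboranyl)oxy]but-3-enoate (boron Z-enolate of 4) | COC(=O)C/C=C(\OB(CCCC)CCCC)N1[C@@H](Cc2ccccc2)COC1=O | intermediate
7 | methyl (3S,4S)-3-{[(4S)-4-benzyl-2-oxo-1,3-oxazolidin-3-yl]carbonyl}-4-[4-(benzyloxy)-3-methoxyphenyl]-4-hydroxybutanoate | COc1cc([C@@H](O)[C@H](CC(=O)OC)C(=O)N2[C@@H](Cc3ccccc3)COC2=O)ccc1OCc1ccccc1 | intermediate
8 | (4S)-4-benzyl-3-{[(2S,3S)-2-[4-(benzyloxy)-3-methoxyphenyl]-5-oxooxolan-3-yl]carbonyl}-1,3-oxazolidin-2-one (trans lactone) | COc1cc([C@H]2OC(=O)C[C@@H]2C(=O)N2[C@@H](Cc3ccccc3)COC2=O)ccc1OCc1ccccc1 | intermediate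
9 | (2S,3S)-2-[4-(benzyloxy)-3-methoxyphenyl]-5-oxooxolane-3-carboperoxoic acid | COc1cc([C@H]2OC(=O)C[C@@H]2C(=O)OO)ccc1OCc1ccccc1 | intermediate
10 | (2S,3S)-2-[4-(benzyloxy)-3-methoxyphenyl]-5-oxooxolane-3-carboxylic acid | COc1cc([C@H]2OC(=O)C[C@@H]2C(=O)O)ccc1OCc1ccccc1 | intermediate
11 | (4R,5S)-5-[4-(benzyloxy)-3-methoxyphenyl]-4-(hydroxymethyl)oxolan-2-one | COc1cc([C@H]2OC(=O)C[C@@H]2CO)ccc1OCc1ccccc1 | intermediate
12 | (4R,5S)-5-[4-(benzyloxy)-3-methoxyphenyl]-4-{[(tert-butyldimethylsilyl)oxy]methyl}oxolan-2-one | COc1cc([C@H]2OC(=O)C[C@@H]2CO[Si](C)(C)C(C)(C)C)ccc1OCc1ccccc1 | intermediate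
13 | 3,4-bis(benzyloxy)benzaldehyde | O=Cc1ccc(OCc2ccccc2)c(OCc2ccccc2)c1 | starting material
14 | potassium enolate of 12 (potassium (4R,5S)-5-aryl-4-(silyloxymethyl)-4,5-dihydrofuran-2-olate) | COc1cc([C@H]2OC([O-])=C[C@@H]2CO[Si](C)(C)C(C)(C)C)ccc1OCc1ccccc1.[K+] | intermediate
15 | (3R,4R,5S)-5-[4-(benzyloxy)-3-methoxyphenyl]-3-{(R)-[3,4-bis(benzyloxy)phenyl](hydroxy)methyl}-4-{[(tert-butyldimethylsilyl)oxy]methyl}oxolan-2-one | COc1cc([C@H]2OC(=O)[C@@H]([C@@H](O)c3ccc(OCc4ccccc4)c(OCc4ccccc4)c3)[C@@H]2CO[Si](C)(C)C(C)(C)C)ccc1OCc1ccccc1 | intermediate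
16 | (3R,4R,5S)-5-[4-(benzyloxy)-3-methoxyphenyl]-3-{(R)-[3,4-bis(benzyloxy)phenyl][(tert-butyldimethylsilyl)oxy]methyl}-4-{[(tert-butyldimethylsilyl)oxy]methyl}oxolan-2-one | COc1cc([C@H]2OC(=O)[C@@H]([C@@H](O[Si](C)(C)C(C)(C)C)c3ccc(OCc4ccccc4)c(OCc4ccccc4)c3)[C@@H]2CO[Si](C)(C)C(C)(C)C)ccc1OCc1ccccc1 | intermediate
17 | (1S,2R,3S)-1-[4-(benzyloxy)-3-methoxyphenyl]-3-{(R)-[3,4-bis(benzyloxy)phenyl][(tert-butyldimethylsilyl)oxy]methyl}-2-{[(tert-butyldimethylsilyl)oxy]methyl}butane-1,4-diol | COc1cc([C@@H](O)[C@@H](CO[Si](C)(C)C(C)(C)C)[C@@H](CO)[C@@H](O[Si](C)(C)C(C)(C)C)c2ccc(OCc3ccccc3)c(OCc3ccccc3)c2)ccc1OCc1ccccc1 | intermediate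
18 | 4-O-(p-toluenesulfonyl) derivative of 17 (primary monotosylate) | COc1cc([C@@H](O)[C@@H](CO[Si](C)(C)C(C)(C)C)[C@@H](COS(=O)(=O)c2ccc(C)cc2)[C@@H](O[Si](C)(C)C(C)(C)C)c2ccc(OCc3ccccc3)c(OCc3ccccc3)c2)ccc1OCc1ccccc1 | intermediate
19 | (2S,3R,4S)-2-[4-(benzyloxy)-3-methoxyphenyl]-4-{(R)-[3,4-bis(benzyloxy)phenyl][(tert-butyldimethylsilyl)oxy]methyl}-3-{[(tert-butyldimethylsilyl)oxy]methyl}oxolane | COc1cc([C@H]2OC[C@@H]([C@@H](O[Si](C)(C)C(C)(C)C)c3ccc(OCc4ccccc4)c(OCc4ccccc4)c3)[C@@H]2CO[Si](C)(C)C(C)(C)C)ccc1OCc1ccccc1 | intermediate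
20 | (R)-[3,4-bis(benzyloxy)phenyl]{(3S,4R,5S)-5-[4-(benzyloxy)-3-methoxyphenyl]-4-(hydroxymethyl)oxolan-3-yl}methanol | COc1cc([C@H]2OC[C@@H]([C@@H](O)c3ccc(OCc4ccccc4)c(OCc4ccccc4)c3)[C@@H]2CO)ccc1OCc1ccccc1 | intermediate
21 | 4-[(R)-hydroxy{(3S,4R,5S)-5-(4-hydroxy-3-methoxyphenyl)-4-(hydroxymethyl)oxolan-3-yl}methyl]benzene-1,2-diol (CNP0197133.1) | COc1cc([C@H]2OC[C@@H]([C@@H](O)c3ccc(O)c(O)c3)[C@@H]2CO)ccc1O | target

**Totals**
Total step count: 12. Longest linear sequence: 12 steps (1 and 2 to 21); aldehydes 5 and 13 enter as bought.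

**Three steps most likely to fail, with fallbacks**

Step 7 (carbinol selectivity of the lactone aldol). The 3,4-trans relationship is dependable, but the erythro preference of the potassium enolate may be modest. The fallback sets out from 12 and returns at 15. The aldol of 12 with 13 is run with lithium diisopropylamide in THF at −78 °C with no attempt at carbinol control. This gives 15 together with its carbinol epimer (3R,4R,5S)-5-[4-(benzyloxy)-3-methoxyphenyl]-3-{(S)-[3,4-bis(benzyloxy)phenyl](hydroxy)methyl}-4-{[(tert-butyldimethylsilyl)oxy]methyl}oxolan-2-one F1. The whole mixture is oxidised with Dess–Martin periodinane/NaHCO3 in CH2Cl2 to the β-keto lactone (3R,4R,5S)-3-[3,4-bis(benzyloxy)benzoyl]-5-[4-(benzyloxy)-3-methoxyphenyl]-4-{[(tert-butyldimethylsilyl)oxy]methyl}oxolan-2-one F2, whose C3 settles in the trans arrangement. F2 is then reduced with Zn(BH4)2 in Et2O at −78 → −20 °C. Hydride adds to the zinc chelate of the two carbonyls from the face opposite the ring C4 carbon, which is expected to give the syn (R) carbinol 15 and so converges both epimers.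

Step 10 (primary versus benzylic hydroxyl discrimination and ring closure). The fallback sets out from 16 and returns at 19. Lactone 16 is half-reduced with iBu2AlH (1.1 equiv) in CH2Cl2 at −78 °C to the lactol (3R,4R,5S)-5-[4-(benzyloxy)-3-methoxyphenyl]-3-{(R)-[3,4-bis(benzyloxy)phenyl][(tert-butyldimethylsilyl)oxy]methyl}-4-{[(tert-butyldimethylsilyl)oxy]methyl}oxolan-2-ol F3, an anomer mixture. F3 is deoxygenated with Et3SiH/BF3·OEt2 in CH2Cl2 at −78 °C (ionic hydrogenation of the cyclic oxocarbenium ion) to give 19 directly. The ring is never opened, so no hydroxyl discrimination is needed.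

Step 12 (over-reduction of the free benzylic alcohol or of the benzylic ring C–O bond during debenzylation). The fallback sets out from 19 and returns at 21. The three benzyl ethers of 19 are hydrogenolysed first (H2, 10% Pd on carbon, EtOAc, rt), while the benzylic alcohol is still masked as its silyl ether. This gives the triphenol 4-[(R)-[(tert-butyldimethylsilyl)oxy]{(3S,4R,5S)-4-{[(tert-butyldimethylsilyl)oxy]methyl}-5-(4-hydroxy-3-methoxyphenyl)oxolan-3-yl}methyl]benzene-1,2-diol F4. Both silyl groups are then removed with Bu4NF buffered with AcOH in THF at 0 °C → rt under argon to give 21.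

**Further compounds**
F1 | step 7 | (3R,4R,5S)-5-[4-(benzyloxy)-3-methoxyphenyl]-3-{(S)-[3,4-bis(benzyloxy)phenyl](hydroxy)methyl}-4-{[(tert-butyldimethylsilyl)oxy]methyl}oxolan-2-one | COc1cc([C@H]2OC(=O)[C@@H]([C@H](O)c3ccc(OCc4ccccc4)c(OCc4ccccc4)c3)[C@@H]2CO[Si](C)(C)C(C)(C)C)ccc1OCc1ccccc1
F2 | step 7 | (3R,4R,5S)-3-[3,4-bis(benzyloxy)benzoyl]-5-[4-(benzyloxy)-3-methoxyphenyl]-4-{[(tert-butyldimethylsilyl)oxy]methyl}oxolan-2-one | COc1cc([C@H]2OC(=O)[C@@H](C(=O)c3ccc(OCc4ccccc4)c(OCc4ccccc4)c3)[C@@H]2CO[Si](C)(C)C(C)(C)C)ccc1OCc1ccccc1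
F3 | step 10 | (3R,4R,5S)-5-[4-(benzyloxy)-3-methoxyphenyl]-3-{(R)-[3,4-bis(benzyloxy)phenyl][(tert-butyldimethylsilyl)oxy]methyl}-4-{[(tert-butyldimethylsilyl)oxy]methyl}oxolan-2-ol (anomer mixture) | COc1cc([C@H]2OC(O)[C@@H]([C@@H](O[Si](C)(C)C(C)(C)C)c3ccc(OCc4ccccc4)c(OCc4ccccc4)c3)[C@@H]2CO[Si](C)(C)C(C)(C)C)ccc1OCc1ccccc1
F4 | step 12 | 4-[(R)-[(tert-butyldimethylsilyl)oxy]{(3S,4R,5S)-4-{[(tert-butyldimethylsilyl)oxy]methyl}-5-(4-hydroxy-3-methoxyphenyl)oxolan-3-yl}methyl]benzene-1,2-diol | COc1cc([C@H]2OC[C@@H]([C@@H](O[Si](C)(C)C(C)(C)C)c3ccc(O)c(O)c3)[C@@H]2CO[Si](C)(C)C(C)(C)C)ccc1O
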